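Reading E at 5.0 h means asking how many powers of ten it has fallen by then, across flasks that differ in their loading of Q.

    Q + E → Q + X (k1 = 0.0149 L mol⁻¹ s⁻¹)
    E ⇌ G (K2 = 10.2, k2 = 4.75 × 10⁻⁵ s⁻¹)
    Z + J → E + J, rate k3*[J]*[Z] (k3 = 0.944 L mol⁻¹ s⁻¹)
    Z + Q → J + E (k4 = 0.00510 L mol⁻¹ s⁻¹)

| setting | Thursday's | Monday's | Wednesday's | Tuesday's | Saturday's |
|---|---|---|---|---|---|
| Z | 0.18 M | 0.18 M | 0.18 M | 0.18 M | 0.18 M |
| Q | 1.2 mol% | 2.5 mol% | 5 mol% | 10 mol% | 20 mol% |
| time | 5.0 h | 5.0 h | 5.0 h | 5.0 h | 5.0 h |

1. [E] at the end for Thursday's, Monday's, Wednesday's, Tuesday's, Saturday's, in this order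
2. the shape of the row from first to last (rises all the way / falls all the way / falls, then rises / hardly changes / rises, then falls)

- "hardly changes" means that all values lie within two and a half points (for a concentration: within two and a half percent of the largest)
- run time (Thursday's): 5.0 h

**How much Q outlasts Z?** Let c be the charge of Q and j the J made. Step 4 makes J at k4[Q][Z] and step 3 uses Z at k3[J][Z], so [Z] cancels. While [Q] stays near c, j grows by (k4/k3)(c/j) per Z used. Integrating over the charge of Z gives j = √(2(k4/k3)c[Z]), with [Z] taken at its charge. For Tuesday's, c = 0.0180 M and j = 0.00592 M, which leaves 0.0121 M of Q.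

**Does E start from the full charge?** Nearly: on Tuesday's, with j as above, Z has a half-life under step 3 of 2.07 min, far shorter than the run.

**And then?** With [Q] steady, E leaves by two pseudo-first-order routes. So the decades lost are D = (k1[Q] + k2)t/ln(10), and Tuesday's gives 1.78, or 0.00300 M of E.

**Where does that weaken?** On Thursday's, the formula puts j at 94.9 % of c, so [Q] near c fails. Yet even the whole charge of Q gives step 1 a first-order constant of 3.22 × 10⁻⁵ s⁻¹ on Thursday's, less than the 4.75 × 10⁻⁵ s⁻¹ of forward step 2, so there the forward step 2 outweighs step 1.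

**And the way back from G?** D drops it, so I hold Saturday's figure loosely.

From Thursday's to Saturday's, D runs 0.384, 0.551, 0.932, 1.78, 3.59. That makes E 0.0743 M, 0.0506 M, 0.0210 M, 0.00300 M, 4.63 × 10⁻⁵ M, falling all the way.

The forecast gave 0.069 M, 0.047 M, 0.02 M, 0.0031 M, 2.000 × 10⁻⁴ M, a row that falls all the way, with Saturday's above mine, and said “the end value falls steadily and steeply as the Q loading rises”.

The flasks end at 0.0708 M, 0.0479 M, 0.0204 M, 0.00332 M, 2.10 × 10⁻⁴ M, and the row falls all the way. Tuesday's keeps 71.0 % of its charge of Q at the end. Its reading of 0.00332 M is a fall of 1.73 decades, against a D of 1.78. On Saturday's, a D of 3.59 puts E at 4.63 × 10⁻⁵ M, while the flask holds 2.10 × 10⁻⁴ M of E beside G at 9.39 % of the Z charged.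

The rate constants are those of an exercise; the rest is arithmetic.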